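**Plan**

1. Numbering (p-menthane): C1 = ring C(CH3)Br, C2 = ring CHBr, C4 = ring CH, C8 = side-chain C(CH3)Br, C9 = CH2Br. Retrosynthesis: cut the four C–Br bonds (C1/C2 back to a C1=C2 alkene, C8–Br back to C8–OH, C9 back to an ester carbon), then cut the C4–C8 bond together with a temporary C1–O–C8 ether bridge.
2. Enabling feature: C1 and C8, the two fully substituted bromine-bearing carbons, stand 1,4 to each other across C4. One oxygen between them closes a 2-oxabicyclo[2.2.2]oct-5-ene, the [4+2] adduct of 1-methylcyclohexa-1,3-diene and the ketone C=O of ethyl pyruvate.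
3. Forward: the diene (two steps from 3-methylcyclohexenone; the carbocycle is preformed) and the pyruvate are joined in one cycloaddition that forms C4–C8 and C1–O together. The ester then becomes CH2Br, hydride opening of the allylic ether bridge with double-bond shift unveils the C1=C2 alkene and C8–OH, and Br2 followed by HBr completes the target.
4. Stereochemistry: C4 and C8 come from the catalyst-controlled endo cycloaddition. C1 and C2 come from diaxial anti addition of Br2 steered by the equatorial C4 substituent. C8–Br replaces C8–OH with retention through participation of the C9 bromine.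

Key step: step 3

Remark: the sense of induction of the copper(II)–bisoxazoline catalyst is taken from the square-planar chelate model for α-keto esters, which assigns the required re-face addition to the (R,R)-ligand, and the copper-bound ester is assumed to take the endo position.

**Route**

Step 1
Reactants: 1 3-methylcyclohex-2-en-1-one; 2 4-methylbenzenesulfonohydrazide
Product: 3 4-methyl-N'-(3-methylcyclohex-2-en-1-ylidene)benzenesulfonohydrazide
Conditions: EtOH, cat. HCl, 60 °C → rt
Reagents that add atoms: none
Why: Acid-catalysed condensation of the ketone with the sulfonyl hydrazide (hydrazone formation) should give the tosylhydrazone; no stereocentre is formed.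

Step 2
Reactants: 3 4-methyl-N'-(3-methylcyclohex-2-en-1-ylidene)benzenesulfonohydrazide
Product: 5 1-methylcyclohexa-1,3-diene, via dienyllithium 4 (not isolated)
Conditions: MeLi (2.2 equiv), Et2O, 0 °C → rt; then H2O
Reagents that add atoms: none
Why: Shapiro reaction of a conjugated tosylhydrazone: the second equivalent of base removes the α'-proton at the ring CH2 next to C=N, loss of sulfinate and dinitrogen leaves the dienyllithium, and water protonates it to the homoannular diene with the methyl group on a diene terminus; no stereocentre is formed.

Step 3
Reactants: 5 1-methylcyclohexa-1,3-diene; 6 ethyl 2-oxopropanoate (ethyl pyruvate)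
Product: 7 ethyl (1S,3R,4R)-1,3-dimethyl-2-oxabicyclo[2.2.2]oct-5-ene-3-carboxylate
Conditions: Cu(OTf)2 (10 mol%), 2,2'-(propane-2,2-diyl)bis[(4R)-4-tert-butyl-4,5-dihydro-1,3-oxazole] (11 mol%), CH2Cl2, 0 °C → rt
Reagents that add atoms: none
Why: Hetero-Diels–Alder reaction: ethyl pyruvate is bound to the square-planar copper(II)–bisoxazoline centre through its ketone and ester oxygens, and the s-cis-locked diene adds to the exposed ketone face in a concerted, asynchronous [4+2] cycloaddition in which the bond from the unsubstituted diene terminus to the ketone carbon runs ahead of the bond from the ketone oxygen to the methyl-bearing terminus. The closest known reaction type is the copper–bisoxazoline-catalysed cycloaddition of α-keto esters to cyclohexa-1,3-diene. The one ring closed is the oxygen-containing six-membered ring of the 2-oxabicyclo[2.2.2]oct-5-ene, formed by suprafacial [4+2] addition across the 1,4-positions of the diene. The quaternary carbinol carbon C3 of the bicycle is set by the ligand, whose tert-butyl groups leave only the re face of the chelated ketone open; the bridgehead CH (C4) follows from the endo orientation of the copper-bound ester beneath the diene, and bridgehead C1 is then fixed by the bicyclic geometry. The step needs regioselectivity, secured by the methyl group, which stabilises positive charge at its own terminus so that oxygen bonds there and carbon bonds to the unhindered CH terminus, and endo selectivity, secured by the two-point binding of the keto ester.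

Step 4
Reactants: 7 ethyl (1S,3R,4R)-1,3-dimethyl-2-oxabicyclo[2.2.2]oct-5-ene-3-carboxylate
Product: 8 [(1S,3R,4R)-1,3-dimethyl-2-oxabicyclo[2.2.2]oct-5-en-3-yl]methanol
Conditions: LiAlH4, Et2O, 0 °C; H2O then aq NaOH work-up
Reagents that add atoms: none
Why: Hydride reduction of the α-alkoxy ester should give the primary alcohol, while the bridged tertiary allylic ether and the alkene are inert to the hydride; no stereocentre is touched.

Step 5
Reactants: 8 [(1S,3R,4R)-1,3-dimethyl-2-oxabicyclo[2.2.2]oct-5-en-3-yl]methanol
Product: 10 (1S,3R,4R)-3-(bromomethyl)-1,3-dimethyl-2-oxabicyclo[2.2.2]oct-5-ene, via triflate 9 (not isolated)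
Conditions: Tf2O, 2,6-lutidine, CH2Cl2, −78 °C; then LiBr, THF, −78 °C → rt
Reagents that add atoms: lithium bromide, [Li+].[Br-]
Why: Triflation followed by SN2 displacement with bromide should convert the hindered primary carbinol, which sits on a fully substituted ether carbon, into the bromomethyl group at low temperature, as in displacements of primary triflates next to quaternary ether carbons in carbohydrates; the stereocentres are untouched, and the oxygen stays tied up in the bridge so that it cannot trap the cation of step 6.

Step 6
Reactants: 10 (1S,3R,4R)-3-(bromomethyl)-1,3-dimethyl-2-oxabicyclo[2.2.2]oct-5-ene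
Product: 11 (2R)-1-bromo-2-[(1R)-4-methylcyclohex-3-en-1-yl]propan-2-ol
Conditions: Et3SiH (3 equiv), BF3·OEt2 (1.2 equiv), CH2Cl2, −78 → −40 °C; aq NaHCO3
Reagents that add atoms: none
Why: Ionic hydrogenation with allylic transposition: the Lewis acid ionises the tertiary allylic C1–O bond of the bridge and the silane delivers hydride to the secondary terminus of the allyl cation (formal SN2' reduction), which moves the double bond to the methyl-bearing carbon, releases the tertiary carbinol and leaves the ring CH and carbinol stereocentres as set in step 3.

Step 7
Reactants: 11 (2R)-1-bromo-2-[(1R)-4-methylcyclohex-3-en-1-yl]propan-2-ol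
Product: 12 (2R)-1-bromo-2-[(1R,3S,4S)-3,4-dibromo-4-methylcyclohexyl]propan-2-ol
Conditions: Br2 (1.05 equiv), CH2Cl2, −78 °C, dark
Reagents that add atoms: bromine, BrBr
Why: Electrophilic anti addition of bromine to the trisubstituted ring alkene proceeds through the bromonium ion and chair-like diaxial opening (Fürst–Plattner rule) with bromide entering at the tertiary carbon, so that with the side chain equatorial both new C–Br bonds are axial and trans, which sets the ring C(CH3)Br and CHBr centres as (S,S) relative to the (R)-configured ring CH; the low temperature should keep the tertiary hydroxyl from intercepting the bromonium ion.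

Step 8
Reactants: 12 (2R)-1-bromo-2-[(1R,3S,4S)-3,4-dibromo-4-methylcyclohexyl]propan-2-ol
Product: 13 (1S,2S,4R)-1,2-dibromo-4-[(2R)-1,2-dibromopropan-2-yl]-1-methylcyclohexane
Conditions: HBr (anhydrous, excess), CH2Cl2, −30 → 0 °C
Reagents that add atoms: hydrogen bromide, Br
Why: SN1 substitution of the tertiary alcohol with neighbouring-group participation: the bromine of the adjacent CH2Br group displaces the protonated hydroxyl from the rear to give a bromonium ion on the face opposite the departing water, and bromide reopens it at the tertiary carbon, so C–OH is replaced by C–Br with net retention (double inversion), the ring alkene having been consumed beforehand so that it cannot accept the bromonium ion.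

**Compound list**

1 | 3-methylcyclohex-2-en-1-one | CC1=CC(=O)CCC1 | starting material
2 | 4-methylbenzenesulfonohydrazide | Cc1ccc(cc1)S(=O)(=O)NN | starting material
3 | 4-methyl-N'-(3-methylcyclohex-2-en-1-ylidene)benzenesulfonohydrazide | CC1=CC(=NNS(=O)(=O)c2ccc(C)cc2)CCC1 | intermediate
4 | (3-methylcyclohexa-1,3-dien-1-yl)lithium | [Li]C1=CCCC(C)=C1 | intermediate
5 | 1-methylcyclohexa-1,3-diene | CC1=CC=CCC1 | intermediate
6 | ethyl 2-oxopropanoate (ethyl pyruvate) | CCOC(=O)C(C)=O | starting material
7 | ethyl (1S,3R,4R)-1,3-dimethyl-2-oxabicyclo[2.2.2]oct-5-ene-3-carboxylate (ester on the side of the C5=C6 bridge) | C[C@](O1)(C(=O)OCC)[C@@H]2CC[C@@]1(C)C=C2 | intermediate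
8 | [(1S,3R,4R)-1,3-dimethyl-2-oxabicyclo[2.2.2]oct-5-en-3-yl]methanol | C[C@](O1)(CO)[C@@H]2CC[C@@]1(C)C=C2 | intermediate
9 | [(1S,3R,4R)-1,3-dimethyl-2-oxabicyclo[2.2.2]oct-5-en-3-yl]methyl trifluoromethanesulfonate | C[C@](O1)(COS(=O)(=O)C(F)(F)F)[C@@H]2CC[C@@]1(C)C=C2 | intermediate
10 | (1S,3R,4R)-3-(bromomethyl)-1,3-dimethyl-2-oxabicyclo[2.2.2]oct-5-ene | C[C@](O1)(CBr)[C@@H]2CC[C@@]1(C)C=C2 | intermediate
11 | (2R)-1-bromo-2-[(1R)-4-methylcyclohex-3-en-1-yl]propan-2-ol | C[C@](O)(CBr)[C@@H]1CCC(C)=CC1 | intermediate
12 | (2R)-1-bromo-2-[(1R,3S,4S)-3,4-dibromo-4-methylcyclohexyl]propan-2-ol (ring bromines trans-diaxial, side chain equatorial) | C[C@](O)(CBr)[C@@H]1CC[C@](C)(Br)[C@@H](Br)C1 | intermediate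
13 | (1S,2S,4R)-1,2-dibromo-4-[(2R)-1,2-dibromopropan-2-yl]-1-methylcyclohexane | C[C@](Br)(CBr)[C@@H]1CC[C@](C)(Br)[C@@H](Br)C1 | target

**Step count and risks**

Total step count: 8. Longest linear sequence: 8 steps (1 → 13).

Steps most likely to fail:

1. Step 3. The cycloaddition may lose endo/exo or facial discrimination, or its polarised transition state may leak into a carbonyl-ene pathway or into Lewis-acid ionisation of the adduct. The fallback replaces catalyst control by auxiliary control, sets out from 5 and comes back at 8. Pyruvic acid would be esterified with trans-2-phenylcyclohexan-1-ol of the handedness required for 8 (DCC, DMAP) to trans-2-phenylcyclohexyl 2-oxopropanoate F1. F1 and 5 with SnCl4 (CH2Cl2, −78 °C) should react through the tin-chelated keto ester, one face of which is screened by the phenyl ring, to give trans-2-phenylcyclohexyl (1S,3R,4R)-1,3-dimethyl-2-oxabicyclo[2.2.2]oct-5-ene-3-carboxylate F2. F2 would be purified by crystallisation and reduced with LiAlH4 to 8, with recovery of the auxiliary alcohol.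

2. Step 6. The allyl cation may be diverted from hydride capture at the secondary terminus into capture at the tertiary terminus, proton loss to dienes, fragmentation back to diene and ketone, or over-reduction of the tertiary carbinol. The fallback replaces the cationic opening by nickel-catalysed hydroalumination and β-alkoxide elimination, sets out from 8 and comes back at 11. Treatment of 8 with excess DIBAL-H and cat. Ni(cod)2/dppb in toluene should place aluminium next to the oxygen-bearing bridgehead and expel the alkoxide, giving (2R)-2-[(1R)-4-methylcyclohex-3-en-1-yl]propane-1,2-diol F3. TsCl in pyridine (0 °C) would sulfonylate the primary hydroxyl to (2R)-2-hydroxy-2-[(1R)-4-methylcyclohex-3-en-1-yl]propyl 4-methylbenzenesulfonate F4. LiBr in acetone at reflux would replace the sulfonate by bromide and return to 11.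

3. Step 8. Configuration at the side-chain carbinol carbon may be eroded by bond rotation in a weakly bridged β-bromo cation, by bromide attack at the CH2 terminus of the bromonium ion, by elimination and re-addition of HBr, or by a 1,2-hydride shift from the ring CH. The fallback avoids protic acid, sets out from 12 and comes back at 13. K2CO3 in MeOH (0 °C) would close the bromohydrin to (2R)-2-[(1R,3S,4S)-3,4-dibromo-4-methylcyclohexyl]-2-methyloxirane F5 with retention at the tertiary carbon. Ph3PBr2 (CH2Cl2, 0 °C), the known direct conversion of oxiranes into vicinal dibromides, should then open the phosphonium-activated oxirane at the CH2 terminus and expel the tertiary oxyphosphonium group with participation of the new C–Br bond, giving 13.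

Further compounds
F1 | step 3 | trans-2-phenylcyclohexyl 2-oxopropanoate (one enantiomer; the SMILES of F1 and F2 omit the stereocentres of the auxiliary) | CC(=O)C(=O)OC1CCCCC1c1ccccc1
F2 | step 3 | trans-2-phenylcyclohexyl (1S,3R,4R)-1,3-dimethyl-2-oxabicyclo[2.2.2]oct-5-ene-3-carboxylate | C[C@](O1)(C(=O)OC3CCCCC3c3ccccc3)[C@@H]2CC[C@@]1(C)C=C2
F3 | step 6 | (2R)-2-[(1R)-4-methylcyclohex-3-en-1-yl]propane-1,2-diol | C[C@](O)(CO)[C@@H]1CCC(C)=CC1
F4 | step 6 | (2R)-2-hydroxy-2-[(1R)-4-methylcyclohex-3-en-1-yl]propyl 4-methylbenzenesulfonate | C[C@](O)(COS(=O)(=O)c1ccc(C)cc1)[C@@H]1CCC(C)=CC1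
F5 | step 8 | (2R)-2-[(1R,3S,4S)-3,4-dibromo-4-methylcyclohexyl]-2-methyloxirane | C[C@]1(CO1)[C@@H]1CC[C@](C)(Br)[C@@H](Br)C1
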